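1. Retrosynthesis: the four aryl O–CH2OMe bonds are cut first, then the C3–OH bond, then the C2–C1′ bond between ring C and ring B. This leaves 5,7-bis(methoxymethoxy)-8-prenylchromone and a fully substituted ring B boronic acid.
2. Enabling feature: C2 is a benzylic ether carbon β to the C4 ketone and bonded to C1′ of ring B, so C2–C1′ is the bond a 1,4-addition of an aryl metal to the C2=C3 enone of a chromone would make.
3. Forward: rings A and C are bought together as 5,7-dihydroxychromone and gain the 8-prenyl group by an O5→C6→C8 Claisen–Cope shift. Ring B comes from resorcinol and receives geranyl, prenyl and boron by three successive ortho-lithiations.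
4. The halves are joined at C2–C1′ (no ring closes), C3 is hydroxylated through the enolate, and the MOM ethers are removed last.
5. Stereochemistry: C2 comes from the chiral bisphosphine on rhodium (the 2S flavanone is spatially the 2R of the target). C3 comes from oxidant attack anti to the C2 aryl group (2,3-trans, 3R). The E olefin comes unchanged from geranyl bromide.

Key step: step 9

Assumption: the (S)-bisphosphine is expected to give the 2S flavanone by analogy with its additions to 2-cyclohexenone; if the chromone shows the opposite sense, the ligand antipode is used.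

Abbreviations: MOM = methoxymethyl; prenyl = 3-methylbut-2-en-1-yl; geranyl = (2E)-3,7-dimethylocta-2,6-dien-1-yl.

Step 1
Reactants: 1 5,7-dihydroxychromone
Product: 2 5-hydroxy-7-(methoxymethoxy)chromone
Conditions: MOMCl (1.1 equiv), K2CO3 (1.5 equiv), acetone, 0 °C → rt
Reagents that add atoms: chloromethyl methyl ether (MOMCl), COCCl
Why: Williamson-type MOM ether formation; the 5-OH is held in a hydrogen bond to the C4 carbonyl, so one equivalent of MOMCl with a weak base should alkylate only the free, vinylogously acidic 7-OH.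

Step 2
Reactants: 2 5-hydroxy-7-(methoxymethoxy)chromone; 3 prenyl bromide
Product: 4 7-(methoxymethoxy)-5-(prenyloxy)chromone
Conditions: 3 (1.5 equiv), K2CO3 (2 equiv), DMF, 40 °C
Reagents that add atoms: none
Why: Williamson O-alkylation of the one remaining phenol with the primary allylic bromide; carbonate in DMF breaks the chelate and should give SN2 attack at oxygen rather than C-alkylation.

Step 3
Reactants: 4 7-(methoxymethoxy)-5-(prenyloxy)chromone
Product: 7 5-hydroxy-7-(methoxymethoxy)-8-prenylchromone, via ortho-dienone 5 (not isolated), via para-dienone 6 (not isolated)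
Conditions: Eu(fod)3 (10 mol %), NaHCO3, PhCl, 85 °C
Reagents that add atoms: none
Why: A Lewis-acid-promoted aromatic Claisen rearrangement to C6, the only free ortho carbon, gives dienone 5 with a reverse prenyl group, and a Cope shift to C8 followed by tautomerisation (para-Claisen–Cope sequence) should give the normal 8-prenyl phenol; europium chelation by O5 and the C4 carbonyl lowers the temperature needed and NaHCO3 protects the MOM ether.

Step 4
Reactants: 7 5-hydroxy-7-(methoxymethoxy)-8-prenylchromone
Product: 9 5,7-bis(methoxymethoxy)-8-prenylchromone, via sodium phenoxide 8 (not isolated)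
Conditions: NaH (1.2 equiv), DMF, 0 °C; MOMCl (1.3 equiv), 0 °C → rt
Reagents that add atoms: chloromethyl methyl ether (MOMCl), COCCl
Why: Williamson MOM ether formation through the sodium phenoxide, NaH being needed because the 5-OH is chelated to the C4 carbonyl; the chromone enone and the prenyl olefin are inert here.

Step 5
Reactants: 10 resorcinol
Product: 11 1,3-bis(methoxymethoxy)benzene
Conditions: MOMCl (2.5 equiv), i-Pr2NEt (3 equiv), CH2Cl2, 0 °C → rt
Reagents that add atoms: chloromethyl methyl ether (MOMCl), COCCl
Why: Twofold MOM ether formation (amine-base Williamson alkylation) of both phenols installs the two groups that direct all three later metalations.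

Step 6
Reactants: 11 1,3-bis(methoxymethoxy)benzene; 12 geranyl bromide
Product: 14 2-geranyl-1,3-bis(methoxymethoxy)benzene, via aryllithium 13 (not isolated)
Conditions: n-BuLi (1.1 equiv), THF, 0 °C → rt; CuI (10 mol %), 12 (1.1 equiv), −78 °C → rt
Reagents that add atoms: none
Why: Directed ortho-metalation occurs at C2, the position flanked by both OMOM groups, and copper-catalysed SN2 allylic substitution at the primary carbon of the bromide should attach the geranyl group with its E olefin unchanged.

Step 7
Reactants: 14 2-geranyl-1,3-bis(methoxymethoxy)benzene; 3 prenyl bromide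
Product: 16 2-geranyl-1,3-bis(methoxymethoxy)-4-prenylbenzene, via aryllithium 15 (not isolated)
Conditions: n-BuLi (1.2 equiv), TMEDA (1.2 equiv), THF, 0 °C; CuI (10 mol %), 3 (1.3 equiv), −78 °C → rt
Reagents that add atoms: none
Why: A second directed ortho-metalation occurs ortho to one OMOM group (C4 and C6 are equivalent by symmetry, and lithium coordination to the acetal oxygens should outrun deprotonation of the benzylic–allylic CH2), followed by copper-catalysed SN2 allylation as in step 6.

Step 8
Reactants: 16 2-geranyl-1,3-bis(methoxymethoxy)-4-prenylbenzene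
Product: 19 3-geranyl-2,4-bis(methoxymethoxy)-5-prenylphenylboronic acid, via aryllithium 17 (not isolated), via lithium triisopropoxyborate 18 (not isolated)
Conditions: n-BuLi (1.3 equiv), TMEDA (1.3 equiv), THF, 0 °C; B(Oi-Pr)3 (2 equiv), −78 °C → rt; AcOH, H2O, 0 °C
Reagents that add atoms: triisopropyl borate, CC(C)OB(OC(C)C)OC(C)C; water, O
Why: The third directed ortho-metalation can only occur at C6, the one remaining position ortho to an OMOM group, and electrophilic borylation followed by mildly acidic hydrolysis of the ate complex should give the boronic acid without loss of the MOM ethers.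

Step 9
Reactants: 9 5,7-bis(methoxymethoxy)-8-prenylchromone; 19 3-geranyl-2,4-bis(methoxymethoxy)-5-prenylphenylboronic acid
Product: 20 (2S)-2-[3-geranyl-2,4-bis(methoxymethoxy)-5-prenylphenyl]-5,7-bis(methoxymethoxy)-8-prenylchroman-4-one
Conditions: 19 (1.5 equiv, in portions), [RhCl(C2H4)2]2 (3 mol %), (S)-MeO-F12-BIPHEP [(S)-6,6′-dimethoxy-2,2′-bis(bis(3,4,5-trifluorophenyl)phosphino)biphenyl] (6.6 mol %), KOH (20 mol %), toluene/H2O 10:1, 40 °C
Reagents that add atoms: none
Why: The aryl group of 19 transmetalates from boron to a hydroxo complex of monovalent rhodium, the aryl–rhodium bond inserts across C2=C3 of chromone 9 to give an oxa-π-allyl rhodium enolate, and protonolysis by water releases flavanone 20 and regenerates the rhodium hydroxide. The closest known reaction is the Hayashi–Miyaura asymmetric 1,4-addition of arylboronic acids to chromones, which gives enantioenriched flavanones. Only the C2–C1′ bond forms and no ring closes, because ring C is already present as the pyranone. The new C2 stereocentre is set by the chiral bisphosphine, the (S) ligand being chosen because its (S)-3-arylcyclohexanone products from 2-cyclohexenone correspond spatially to the (2S)-flavanone. The step needs enantioface selectivity at C2 and 1,4- rather than 1,2-addition; the unsubstituted C2 of 9, the single ortho substituent (2-OMOM) of the aryl partner and the masking of every phenol as a MOM ether favour this, and the boron position fixes the site on ring B. The trisubstituted side-chain olefins should not insert, and the nearly neutral medium should prevent retro-oxa-Michael racemisation of C2.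

Step 10
Reactants: 20 (2S)-2-[3-geranyl-2,4-bis(methoxymethoxy)-5-prenylphenyl]-5,7-bis(methoxymethoxy)-8-prenylchroman-4-one
Product: 23 (2R,3R)-2-[3-geranyl-2,4-bis(methoxymethoxy)-5-prenylphenyl]-3-hydroxy-5,7-bis(methoxymethoxy)-8-prenylchroman-4-one, via potassium enolate 21 (not isolated), via potassium alkoxide 22 (not isolated)
Conditions: KN(SiMe3)2 (1.15 equiv), THF, −78 °C; (±)-trans-3-phenyl-2-(phenylsulfonyl)oxaziridine (1.5 equiv), −78 °C; AcOH, −78 °C
Reagents that add atoms: 3-phenyl-2-(phenylsulfonyl)oxaziridine, O=S(=O)(c1ccccc1)N1OC1c1ccccc1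
Why: Davis oxidation of a ketone enolate: KN(SiMe3)2 can only enolise toward C3, the N-sulfonyloxaziridine transfers oxygen to the enolate face anti to the pseudo-equatorial C2 aryl group to give the 2,3-trans (3R) alcohol, the isolated trisubstituted olefins are not epoxidised by this reagent at −78 °C, and the low temperature and acidic quench should suppress β-elimination of the ring oxygen so that C2 is untouched (its descriptor changes from S to R only because C3 gains priority).

Step 11
Reactants: 23 (2R,3R)-2-[3-geranyl-2,4-bis(methoxymethoxy)-5-prenylphenyl]-3-hydroxy-5,7-bis(methoxymethoxy)-8-prenylchroman-4-one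
Product: 24 (2R,3R)-2-(3-geranyl-2,4-dihydroxy-5-prenylphenyl)-3,5,7-trihydroxy-8-prenylchroman-4-one (target CNP0149909.1)
Conditions: 3 M aq HCl/MeOH (1:9), 40 °C, stopped as soon as the last MOM ether is consumed
Reagents that add atoms: none
Why: Acid-catalysed acetal exchange with methanol cleaves all four aryl MOM ethers, and the dilute acid, low temperature and short time are chosen so that the ortho-prenyl and ortho-geranyl phenols should not cyclise to chromans and the trans-dihydroflavonol should not epimerise.

Compound list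
1 | 5,7-dihydroxychromone (5,7-dihydroxy-4H-chromen-4-one) | O=c1ccoc2cc(O)cc(O)c12 | starting material
2 | 5-hydroxy-7-(methoxymethoxy)chromone | O=c1ccoc2cc(OCOC)cc(O)c12 | intermediate
3 | prenyl bromide (1-bromo-3-methylbut-2-ene) | CC(C)=CCBr | starting material
4 | 7-(methoxymethoxy)-5-(prenyloxy)chromone | O=c1ccoc2cc(OCOC)cc(OCC=C(C)C)c12 | intermediate
5 | ortho-dienone formed in situ: 7-(methoxymethoxy)-6-(2-methylbut-3-en-2-yl)-6H-chromene-4,5-dione | O=C1C=COC2=C1C(=O)C(C(C)(C)C=C)C(OCOC)=C2 | intermediate
6 | para-dienone formed in situ: 7-(methoxymethoxy)-8-prenyl-8H-chromene-4,5-dione | O=C1C=COC2=C1C(=O)C=C(OCOC)C2CC=C(C)C | intermediate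
7 | 5-hydroxy-7-(methoxymethoxy)-8-prenylchromone | O=c1ccoc2c(CC=C(C)C)c(OCOC)cc(O)c12 | intermediate
8 | sodium 7-(methoxymethoxy)-4-oxo-8-prenylchromen-5-olate, formed in situ | [Na+].O=c1ccoc2c(CC=C(C)C)c(OCOC)cc([O-])c12 | intermediate
9 | 5,7-bis(methoxymethoxy)-8-prenylchromone | O=c1ccoc2c(CC=C(C)C)c(OCOC)cc(OCOC)c12 | intermediate
10 | resorcinol | Oc1cccc(O)c1 | starting material
11 | 1,3-bis(methoxymethoxy)benzene | COCOc1cccc(OCOC)c1 | intermediate
12 | geranyl bromide ((2E)-1-bromo-3,7-dimethylocta-2,6-diene) | CC(C)=CCC/C(C)=C/CBr | starting material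
13 | 2,6-bis(methoxymethoxy)phenyllithium, formed in situ | [Li]c1c(OCOC)cccc1OCOC | intermediate
14 | 2-geranyl-1,3-bis(methoxymethoxy)benzene | CC(C)=CCC/C(C)=C/Cc1c(OCOC)cccc1OCOC | intermediate
15 | 3-geranyl-2,4-bis(methoxymethoxy)phenyllithium, formed in situ | CC(C)=CCC/C(C)=C/Cc1c(OCOC)c([Li])ccc1OCOC | intermediate
16 | 2-geranyl-1,3-bis(methoxymethoxy)-4-prenylbenzene | CC(C)=CCC/C(C)=C/Cc1c(OCOC)c(CC=C(C)C)ccc1OCOC | intermediate
17 | 3-geranyl-2,4-bis(methoxymethoxy)-5-prenylphenyllithium, formed in situ | CC(C)=CCC/C(C)=C/Cc1c(OCOC)c(CC=C(C)C)cc([Li])c1OCOC | intermediate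
18 | lithium [3-geranyl-2,4-bis(methoxymethoxy)-5-prenylphenyl]triisopropoxyborate, formed in situ | [Li+].CC(C)=CCC/C(C)=C/Cc1c(OCOC)c(CC=C(C)C)cc([B-](OC(C)C)(OC(C)C)OC(C)C)c1OCOC | intermediate
19 | 3-geranyl-2,4-bis(methoxymethoxy)-5-prenylphenylboronic acid | CC(C)=CCC/C(C)=C/Cc1c(OCOC)c(CC=C(C)C)cc(B(O)O)c1OCOC | intermediate
20 | (2S)-2-[3-geranyl-2,4-bis(methoxymethoxy)-5-prenylphenyl]-5,7-bis(methoxymethoxy)-8-prenylchroman-4-one | CC(C)=CCC/C(C)=C/Cc1c(OCOC)c(CC=C(C)C)cc([C@H]2Oc3c(CC=C(C)C)c(OCOC)cc(OCOC)c3C(=O)C2)c1OCOC | intermediate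
21 | potassium C3–C4 enolate of 20 (2S), formed in situ | [K+].CC(C)=CCC/C(C)=C/Cc1c(OCOC)c(CC=C(C)C)cc([C@H]2Oc3c(CC=C(C)C)c(OCOC)cc(OCOC)c3C([O-])=C2)c1OCOC | intermediate
22 | potassium 3-alkoxide of 23 (2R,3R), formed in situ | [K+].CC(C)=CCC/C(C)=C/Cc1c(OCOC)c(CC=C(C)C)cc([C@H]2Oc3c(CC=C(C)C)c(OCOC)cc(OCOC)c3C(=O)[C@@H]2[O-])c1OCOC | intermediate
23 | (2R,3R)-2-[3-geranyl-2,4-bis(methoxymethoxy)-5-prenylphenyl]-3-hydroxy-5,7-bis(methoxymethoxy)-8-prenylchroman-4-one | CC(C)=CCC/C(C)=C/Cc1c(OCOC)c(CC=C(C)C)cc([C@H]2Oc3c(CC=C(C)C)c(OCOC)cc(OCOC)c3C(=O)[C@@H]2O)c1OCOC | intermediate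
24 | (2R,3R)-2-(3-geranyl-2,4-dihydroxy-5-prenylphenyl)-3,5,7-trihydroxy-8-prenylchroman-4-one (CNP0149909.1) | CC(C)=CCC/C(C)=C/Cc1c(O)c(CC=C(C)C)cc([C@H]2Oc3c(CC=C(C)C)c(O)cc(O)c3C(=O)[C@@H]2O)c1O | target

Total step count: 11 steps.
Longest linear sequence: 7 steps (steps 1–4 then 9–11, or steps 5–8 then 9–11).

Steps most likely to fail

Step 9. Protodeboronation of the electron-rich, ortho-alkoxy boronic acid may outrun transmetalation. Insertion into the electron-rich 5,7-dialkoxychromone may be slow, and the enantioface discrimination may be insufficient with the ortho-substituted aryl group. The fallback sets out from arene 16 and chromone 9 and returns at flavanone 20. Arene 16 is lithiated as in step 8 to aryllithium 17, which is transmetalated with ZnCl2 (THF, −78 → 0 °C) to [3-geranyl-2,4-bis(methoxymethoxy)-5-prenylphenyl]zinc chloride F1. F1 is added to 9 under anhydrous conditions with [RhCl((S)-binap)]2 and Me3SiCl in THF at 20 °C. This is the known asymmetric 1,4-addition of arylzinc chlorides to heterocyclic enones under monovalent rhodium catalysis with chlorosilane trapping. The rhodium enolate is captured as the (2S)-4-(trimethylsilyloxy)-2H-chromene F2, so no water is present to destroy the aryl metal. Brief hydrolysis of F2 (aqueous citric acid, THF, 0 °C) gives 20.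

Step 10. The potassium enolate may eliminate the ring oxygen (ring opening to a chalcone phenoxide, with loss of the C2 configuration on re-closure), or the oxidant may attack both faces. The fallback sets out from flavanone 20 and returns at 23. Soft enolisation with TBSOTf/Et3N (CH2Cl2, 0 °C), which never generates a free enolate, gives the (2S)-4-(tert-butyldimethylsilyloxy)-2H-chromene F3. Rubottom-type oxidation of F3 with the same neutral sulfonyloxaziridine (CHCl3, 25–40 °C) should occur anti to the C2 aryl group, since the silyl enol ether is far more nucleophilic than the trisubstituted olefins. Silyl migration in the silyloxy epoxide then gives the (2R,3R)-3-(tert-butyldimethylsilyloxy)chroman-4-one F4. HF·pyridine in THF removes the silyl group and leaves the MOM ethers, giving 23.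

Step 11. Acid-catalysed cyclisation of the ortho-prenyl and ortho-geranyl phenols to chromans, or cation–olefin cyclisation of the geranyl chain, may compete with acetal cleavage, and deprotection may stop short. The fallback sets out from 23 and returns at target 24. Non-protic cleavage with TMSOTf and 2,2′-bipyridyl (CH2Cl2, 0 °C → rt) converts each aryl MOM ether into an aryl trimethylsilyl ether and silylates the 3-OH, giving the (2R,3R)-pentakis(trimethylsilyl) ether F5. Addition of water at room temperature hydrolyses the silyl ethers to 24 without exposing the free phenols to strong Brønsted acid.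

Further compounds
F1 | step 9 | [3-geranyl-2,4-bis(methoxymethoxy)-5-prenylphenyl]zinc chloride | CC(C)=CCC/C(C)=C/Cc1c(OCOC)c(CC=C(C)C)cc([Zn]Cl)c1OCOC
F2 | step 9 | (2S)-2-[3-geranyl-2,4-bis(methoxymethoxy)-5-prenylphenyl]-5,7-bis(methoxymethoxy)-8-prenyl-4-(trimethylsilyloxy)-2H-chromene | CC(C)=CCC/C(C)=C/Cc1c(OCOC)c(CC=C(C)C)cc([C@H]2Oc3c(CC=C(C)C)c(OCOC)cc(OCOC)c3C(O[Si](C)(C)C)=C2)c1OCOC
F3 | step 10 | (2S)-4-(tert-butyldimethylsilyloxy)-2-[3-geranyl-2,4-bis(methoxymethoxy)-5-prenylphenyl]-5,7-bis(methoxymethoxy)-8-prenyl-2H-chromene | CC(C)=CCC/C(C)=C/Cc1c(OCOC)c(CC=C(C)C)cc([C@H]2Oc3c(CC=C(C)C)c(OCOC)cc(OCOC)c3C(O[Si](C)(C)C(C)(C)C)=C2)c1OCOC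
F4 | step 10 | (2R,3R)-3-(tert-butyldimethylsilyloxy)-2-[3-geranyl-2,4-bis(methoxymethoxy)-5-prenylphenyl]-5,7-bis(methoxymethoxy)-8-prenylchroman-4-one | CC(C)=CCC/C(C)=C/Cc1c(OCOC)c(CC=C(C)C)cc([C@H]2Oc3c(CC=C(C)C)c(OCOC)cc(OCOC)c3C(=O)[C@@H]2O[Si](C)(C)C(C)(C)C)c1OCOC
F5 | step 11 | (2R,3R)-2-[3-geranyl-5-prenyl-2,4-bis(trimethylsilyloxy)phenyl]-8-prenyl-3,5,7-tris(trimethylsilyloxy)chroman-4-one | CC(C)=CCC/C(C)=C/Cc1c(O[Si](C)(C)C)c(CC=C(C)C)cc([C@H]2Oc3c(CC=C(C)C)c(O[Si](C)(C)C)cc(O[Si](C)(C)C)c3C(=O)[C@@H]2O[Si](C)(C)C)c1O[Si](C)(C)C
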